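Ring B is opened at C8–C9 and C5–C10. The feature exploited is the vicinal C9/C10 pair of ring B, quaternary C10 carrying the C20 methyl cis to the C11–C15 chain on C9: this is the imprint of an (E)-2-methyl-2-enal. One catalytic asymmetric Diels–Alder reaction between the citronellol-derived enal and 1-dimethylamino-3-silyloxybutadiene therefore closes ring B, forms both bonds and sets both centres, leaving a C5=C6–C7 enone beside the C1 aldehyde. The C7 ketone then takes up C17 at C8 and, once reduced, relays its configuration to C5 by an isobutyrate Ireland–Claisen shift; aldol closure gives ring A, and moving C6=C7 into conjugation with a C17 aldehyde places the C7=C8 bond.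

Key step: step 3

Assumption: atoms carry labdane numbers (ring A = C1–C5 and C10, ring B = C5–C10, chain C11–C15 with C16 on C13, C17 on C8, C18 and C19 on C4, C20 on C10; "the C20 face" is the face of ring B that carries the C10 methyl and the C9 chain), and the catalyst enantiomer that leads to the (9R,10S) cycloadduct is not assigned in advance.

Step 1
Reactants: 1 (R)-citronellol
Product: 2 tert-butyl{[(3R)-3,7-dimethyloct-6-en-1-yl]oxy}dimethylsilane
Conditions: TBSCl, imidazole, CH2Cl2, rt
Reagents that add atoms: tert-butyldimethylsilyl chloride CC(C)(C)[Si](C)(C)Cl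
Why: Imidazole-promoted silylation of the primary alcohol is chemoselective and leaves the trisubstituted alkene and the C13 centre untouched.

Step 2
Reactants: 2 tert-butyl{[(3R)-3,7-dimethyloct-6-en-1-yl]oxy}dimethylsilane
Product: 4 (2E,6R)-8-(tert-butyldimethylsilyloxy)-2,6-dimethyloct-2-enal, via allylic alcohol 3 (not isolated)
Conditions: SeO2 (0.3 equiv), tBuOOH (3 equiv), salicylic acid (0.1 equiv), CH2Cl2, rt; then MnO2, CH2Cl2, rt
Reagents that add atoms: tert-butyl hydroperoxide CC(C)(C)OO
Why: The SeO2/tBuOOH allylic oxidation (ene reaction followed by a [2,3]-shift) hydroxylates the (E)-methyl group of a trisubstituted alkene selectively, and MnO2 then converges the allylic alcohol and any enal already formed on the (E)-enal without changing the alkene geometry.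

Step 3
Reactants: 4 (2E,6R)-8-(tert-butyldimethylsilyloxy)-2,6-dimethyloct-2-enal; 5 (E)-1-dimethylamino-3-(tert-butyldimethylsilyloxy)buta-1,3-diene
Product: 7 (1S,6R)-6-[(3R)-5-(tert-butyldimethylsilyloxy)-3-methylpentyl]-1-methyl-4-oxocyclohex-2-ene-1-carbaldehyde, via cycloadduct 6 (not isolated)
Conditions: (salen)CrSbF6 (10 mol%, enantiomer giving 7; salen = N,N′-bis(3,5-di-tert-butylsalicylidene)-trans-cyclohexane-1,2-diaminate), 4 Å MS, CH2Cl2, −40 → −20 °C, slow addition of 5; then AcCl, Et2O, −78 °C
Reagents that add atoms: none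
Why: The cationic salen complex of trivalent chromium binds the formyl oxygen of 4, and a concerted, asynchronous [4+2] cycloaddition joins the nucleophilic CH2 terminus of 5 to the enal β-carbon (C8–C9) slightly ahead of the aminated terminus to the α-carbon (C5–C10); acetyl chloride then acylates nitrogen in 6, and loss of N,N-dimethylacetamide and of the silyl group unveils the C5=C6–C7 enone. The closest known reaction is the salen–metal-catalysed enantioselective Diels–Alder reaction of 1-amino-3-siloxydienes with α-alkylacroleins; the extra β-alkyl group slows the catalysed and the background reaction alike, which is why the most reactive (dimethylamino) diene is paired with a cationic catalyst at a somewhat higher temperature. Ring B closes in the cycloaddition itself, by suprafacial addition of the four diene carbons across the C9=C10 alkene, not in a separate cyclisation. The C9/C10 relationship (C20 cis to the chain) is the stereospecific copy of the (E)-alkene, the absolute configuration of both centres is set by the catalyst shielding one face of the bound enal, and the remote C13 centre has no influence. The step needs regioselectivity (secured by the matched polarisation of the aminosiloxydiene and the enal), periselectivity for C=C over the formyl C=O (favoured by conjugate-type attack at the unhindered β-CH while the carbonyl sits next to the fully substituted α-carbon) and enantiofacial selectivity (catalyst control alone).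

Step 4
Reactants: 7 (1S,6R)-6-[(3R)-5-(tert-butyldimethylsilyloxy)-3-methylpentyl]-1-methyl-4-oxocyclohex-2-ene-1-carbaldehyde
Product: 8 (4S,5R)-5-[(3R)-5-(tert-butyldimethylsilyloxy)-3-methylpentyl]-4-(1,3-dioxolan-2-yl)-4-methylcyclohex-2-en-1-one
Conditions: TMSOCH2CH2OTMS, TMSOTf (5 mol%), CH2Cl2, −78 → −20 °C
Reagents that add atoms: 1,2-bis(trimethylsilyloxy)ethane C[Si](C)(C)OCCO[Si](C)(C)C
Why: Noyori acetalisation (bis-silyl glycol, catalytic TMSOTf) converts an aldehyde far faster than a conjugated ketone and does not disturb the primary silyl ether at low temperature, so only C1 is masked.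

Step 5
Reactants: 8 (4S,5R)-5-[(3R)-5-(tert-butyldimethylsilyloxy)-3-methylpentyl]-4-(1,3-dioxolan-2-yl)-4-methylcyclohex-2-en-1-one; 9 benzyl chloromethyl ether
Product: 11 enone 8 carrying a benzyloxymethyl group (C17) on C8 trans to the C9 chain, via lithium dienolate 10 (not isolated)
Conditions: LiN(iPr)2, THF, −78 °C; then 9, DMPU, −78 → −30 °C
Reagents that add atoms: none
Why: Because C10 is quaternary the enone can be deprotonated only at C8, and the resulting cross-conjugated lithium dienolate is C-alkylated by the chloromethyl ether (kinetic enolate alkylation) on the face away from the C9 chain, giving a C8 centre that is erased again in step 15.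

Step 6
Reactants: 11 enone carrying the benzyloxymethyl group on C8
Product: 12 allylic alcohol with the C7 hydroxyl on the C20 face (cis to the C9 chain; trans to C17)
Conditions: NaBH4, CeCl3·7H2O, MeOH, −78 °C
Reagents that add atoms: none
Why: In the Luche 1,2-reduction the enone sits in the half-chair with the C8 and C9 substituents equatorial, so hydride adds axially to C7 from the face opposite the C20 methyl and the chain and leaves the new hydroxyl equatorial on the C20 face, the configuration the [3,3]-shift of step 8 requires.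

Step 7
Reactants: 12 allylic alcohol with the C7 hydroxyl on the C20 face; 13 isobutyryl chloride
Product: 14 C7 isobutyrate of 12
Conditions: 13, pyridine, DMAP (cat.), CH2Cl2, 0 °C → rt
Reagents that add atoms: none
Why: DMAP-catalysed acylation of the secondary allylic alcohol by the acid chloride is routine and proceeds with retention at C7.

Step 8
Reactants: 14 C7 isobutyrate
Product: 17 carboxylic acid with C(CH3)2CO2H on C5 on the C20 face and a C6=C7 alkene, via silyl ketene acetal 15 (not isolated), via trimethylsilyl ester 16 (not isolated)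
Conditions: LiN(iPr)2, TMSCl, THF, −78 °C; then toluene, 90 °C; aq. AcOH work-up
Reagents that add atoms: none
Why: Ireland–Claisen rearrangement: the trimethylsilyl ketene acetal of the isobutyrate shifts suprafacially across the C5=C6–C7 allyl unit, so the C4–C5 bond forms on the face that carried the C7 oxygen (the C20 face), which sets C5 for the trans ring fusion, creates quaternary C4 with both methyl groups and moves the alkene to C6=C7.

Step 9
Reactants: 17 carboxylic acid; 18 methyllithium
Product: 19 methyl ketone (C5–C(CH3)2–C(=O)CH3; C3 carbonyl and C2 methyl)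
Conditions: 18 (4 equiv), Et2O, 0 °C → rt; then H2O
Reagents that add atoms: none
Why: Methyllithium adds to the lithium carboxylate to give a dilithium gem-diolate that is stable until the aqueous quench (ketone synthesis from carboxylic acids), so the methyl ketone forms without over-addition even at this α-quaternary centre.

Step 10
Reactants: 19 methyl ketone
Product: 21 trans-fused bicyclic enone (ring A C1=C2–C3=O; C6=C7; C8–CH2OBn; free C15 hydroxyl), via keto aldehyde 20 (not isolated)
Conditions: 1 M HCl, THF, rt → 40 °C; then NaOMe, MeOH, rt → 50 °C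
Reagents that add atoms: none
Why: Aqueous acid removes the dioxolane and the primary silyl ether, and methoxide then drives the intramolecular aldol condensation of the only enolisable ketone position (C2) onto the non-enolisable C1 aldehyde, closing ring A as a six-membered enone in a 6-(enolendo)-exo-trig mode.

Step 11
Reactants: 21 bicyclic enone
Product: 22 saturated C3 ketone (C6=C7, C8–CH2OBn and C15 hydroxyl unchanged)
Conditions: [(Ph3P)CuH]6 (0.4 equiv), H2O (2 equiv), toluene, rt
Reagents that add atoms: none
Why: The copper hydride hexamer transfers hydride to the β-carbon (C1) of the enone and water protonates the copper enolate (conjugate reduction), which leaves the isolated C6=C7 alkene, the benzyl ether and the free alcohol untouched.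

Step 12
Reactants: 22 saturated C3 ketone
Product: 23 C15 carboxylic acid
Conditions: TEMPO (0.2 equiv), PhI(OAc)2 (2.5 equiv), MeCN/H2O, rt
Reagents that add atoms: water O
Why: TEMPO with PhI(OAc)2 in aqueous acetonitrile oxidises the only free (primary) alcohol through the aldehyde hydrate to the carboxylic acid without affecting the ketone, the alkene or the benzyl ether.

Step 13
Reactants: 23 C15 carboxylic acid
Product: 24 C15 methyl ester
Conditions: Me3SiCHN2, MeOH/toluene, 0 °C
Reagents that add atoms: trimethylsilyldiazomethane C[Si](C)(C)C=[N+]=[N-]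
Why: Trimethylsilyldiazomethane in methanol methylates a carboxylic acid selectively (diazoalkane esterification) and does not react with the hindered ketone.

Step 14
Reactants: 24 C15 methyl ester
Product: 25 C17 primary alcohol (C3 ketone; C6=C7)
Conditions: BCl3, C6HMe5, CH2Cl2, −78 °C; then MeOH
Reagents that add atoms: none
Why: BCl3 ionises the primary benzyl ether at −78 °C and pentamethylbenzene traps the benzyl cation (Lewis acid debenzylation), conditions under which the isolated alkene, the ketone and the methyl ester should survive.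

Step 15
Reactants: 25 C17 primary alcohol
Product: 27 conjugated enal (C7=C8–C17HO; C3 ketone), via β,γ-unsaturated aldehyde 26 (not isolated)
Conditions: Dess–Martin periodinane, CH2Cl2, rt; aqueous wash; then DBU (0.2 equiv), CH2Cl2, rt
Reagents that add atoms: none
Why: Dess–Martin oxidation gives the β,γ-unsaturated aldehyde, whose C8 hydrogen is both α to the formyl group and allylic, so DBU isomerises it through the dienolate (γ-protonation at C6) to the conjugated, trisubstituted C7=C8 enal, the only conjugated isomer that can form.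

Step 16
Reactants: 27 conjugated enal
Product: 28 methyl (3R)-5-[(1S,4aS,6R,8aS)-6-hydroxy-2-(hydroxymethyl)-5,5,8a-trimethyl-1,4,4a,5,6,7,8,8a-octahydronaphthalen-1-yl]-3-methylpentanoate (CNP0313905.1)
Conditions: NaBH4, CeCl3·7H2O, MeOH, −20 → 0 °C
Reagents that add atoms: none
Why: Luche reduction converts the enal 1,2 into the primary allylic alcohol and reduces the C3 ketone by axial hydride attack from the face opposite the axial C4 and C10 methyl groups, giving the equatorial C3 hydroxyl on the C20 face, while the methyl ester is inert to NaBH4.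

Compound list

1 | (R)-citronellol, (3R)-3,7-dimethyloct-6-en-1-ol | OCC[C@H](C)CCC=C(C)C | starting material
2 | tert-butyl{[(3R)-3,7-dimethyloct-6-en-1-yl]oxy}dimethylsilane | CC(C)(C)[Si](C)(C)OCC[C@H](C)CCC=C(C)C | intermediate
3 | (2E,6R)-8-(tert-butyldimethylsilyloxy)-2,6-dimethyloct-2-en-1-ol (not isolated) | CC(C)(C)[Si](C)(C)OCC[C@H](C)CC/C=C(\C)CO | intermediate
4 | (2E,6R)-8-(tert-butyldimethylsilyloxy)-2,6-dimethyloct-2-enal | CC(C)(C)[Si](C)(C)OCC[C@H](C)CC/C=C(\C)C=O | intermediate
5 | (E)-1-dimethylamino-3-(tert-butyldimethylsilyloxy)buta-1,3-diene | CN(C)/C=C/C(=C)O[Si](C)(C)C(C)(C)C | starting material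
6 | cycloadduct: 4-(tert-butyldimethylsilyloxy)-2-(dimethylamino)-1-methyl-6-[(3R)-5-(tert-butyldimethylsilyloxy)-3-methylpentyl]cyclohex-3-ene-1-carbaldehyde, C9 and C10 as in 7, amino-bearing carbon not defined (not isolated) | CC(C)(C)[Si](C)(C)OCC[C@H](C)CC[C@@H]1CC(O[Si](C)(C)C(C)(C)C)=CC(N(C)C)[C@@]1(C)C=O | intermediate
7 | (1S,6R)-6-[(3R)-5-(tert-butyldimethylsilyloxy)-3-methylpentyl]-1-methyl-4-oxocyclohex-2-ene-1-carbaldehyde (ring B; C20 methyl cis to the chain) | CC(C)(C)[Si](C)(C)OCC[C@H](C)CC[C@@H]1CC(=O)C=C[C@@]1(C)C=O | intermediate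
8 | (4S,5R)-5-[(3R)-5-(tert-butyldimethylsilyloxy)-3-methylpentyl]-4-(1,3-dioxolan-2-yl)-4-methylcyclohex-2-en-1-one | CC(C)(C)[Si](C)(C)OCC[C@H](C)CC[C@@H]1CC(=O)C=C[C@@]1(C)C2OCCO2 | intermediate
9 | benzyl chloromethyl ether | ClCOCc1ccccc1 | starting material
10 | lithium dienolate of 8 (C7–OLi, C7=C8, C5=C6) (not isolated) | CC(C)(C)[Si](C)(C)OCC[C@H](C)CC[C@@H]1C=C(O[Li])C=C[C@@]1(C)C2OCCO2 | intermediate
11 | enone 8 with a benzyloxymethyl group (C17) on C8, trans to the C9 chain | CC(C)(C)[Si](C)(C)OCC[C@H](C)CC[C@@H]1[C@@H](COCc2ccccc2)C(=O)C=C[C@@]1(C)C3OCCO3 | intermediate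
12 | allylic alcohol from 11, C7–OH on the C20 face (cis to the C9 chain, trans to C17) | CC(C)(C)[Si](C)(C)OCC[C@H](C)CC[C@@H]1[C@@H](COCc2ccccc2)[C@H](O)C=C[C@@]1(C)C3OCCO3 | intermediate
13 | isobutyryl chloride (2-methylpropanoyl chloride) | CC(C)C(Cl)=O | starting material
14 | C7 isobutyrate of 12 | CC(C)(C)[Si](C)(C)OCC[C@H](C)CC[C@@H]1[C@@H](COCc2ccccc2)[C@H](OC(=O)C(C)C)C=C[C@@]1(C)C3OCCO3 | intermediate
15 | O-trimethylsilyl ketene acetal of 14 (not isolated) | CC(C)(C)[Si](C)(C)OCC[C@H](C)CC[C@@H]1[C@@H](COCc2ccccc2)[C@H](OC(O[Si](C)(C)C)=C(C)C)C=C[C@@]1(C)C3OCCO3 | intermediate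
16 | trimethylsilyl ester of 17 (not isolated) | CC(C)(C)[Si](C)(C)OCC[C@H](C)CC[C@@H]1[C@@H](COCc2ccccc2)C=C[C@H](C(C)(C)C(=O)O[Si](C)(C)C)[C@@]1(C)C3OCCO3 | intermediate
17 | 2-methyl-2-(ring B C5)propanoic acid: C5 bears C(CH3)2CO2H on the C20 face, C6=C7, C8–CH2OBn, C10 dioxolanyl | CC(C)(C)[Si](C)(C)OCC[C@H](C)CC[C@@H]1[C@@H](COCc2ccccc2)C=C[C@H](C(C)(C)C(=O)O)[C@@]1(C)C3OCCO3 | intermediate
18 | methyllithium | [Li]C | starting material
19 | methyl ketone from 17 (C5–C(CH3)2–C(=O)CH3) | CC(C)(C)[Si](C)(C)OCC[C@H](C)CC[C@@H]1[C@@H](COCc2ccccc2)C=C[C@H](C(C)(C)C(C)=O)[C@@]1(C)C3OCCO3 | intermediate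
20 | keto aldehyde with free C1 formyl group and free C15 hydroxyl (not isolated) | OCC[C@H](C)CC[C@@H]1[C@@H](COCc2ccccc2)C=C[C@H](C(C)(C)C(C)=O)[C@@]1(C)C=O | intermediate
21 | trans-fused bicyclic enone: C1=C2–C3=O in ring A, C6=C7 in ring B, C8–CH2OBn trans to the chain, C15–OH | OCC[C@H](C)CC[C@@H]1[C@@H](COCc3ccccc3)C=C[C@@H]2C(C)(C)C(=O)C=C[C@@]12C | intermediate
22 | saturated C3 ketone from 21 | OCC[C@H](C)CC[C@@H]1[C@@H](COCc3ccccc3)C=C[C@@H]2C(C)(C)C(=O)CC[C@@]12C | intermediate
23 | C15 carboxylic acid from 22 | OC(=O)C[C@H](C)CC[C@@H]1[C@@H](COCc3ccccc3)C=C[C@@H]2C(C)(C)C(=O)CC[C@@]12C | intermediate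
24 | C15 methyl ester from 23 | COC(=O)C[C@H](C)CC[C@@H]1[C@@H](COCc3ccccc3)C=C[C@@H]2C(C)(C)C(=O)CC[C@@]12C | intermediate
25 | C17 primary alcohol from 24 (C3 ketone, C6=C7) | COC(=O)C[C@H](C)CC[C@@H]1[C@@H](CO)C=C[C@@H]2C(C)(C)C(=O)CC[C@@]12C | intermediate
26 | β,γ-unsaturated C17 aldehyde (C6=C7) (not isolated) | COC(=O)C[C@H](C)CC[C@@H]1[C@@H](C=O)C=C[C@@H]2C(C)(C)C(=O)CC[C@@]12C | intermediate
27 | conjugated enal (C7=C8–C17HO) with C3 ketone | COC(=O)C[C@H](C)CC[C@@H]1C(C=O)=CC[C@@H]2C(C)(C)C(=O)CC[C@@]12C | intermediate
28 | methyl (3R)-5-[(1S,4aS,6R,8aS)-6-hydroxy-2-(hydroxymethyl)-5,5,8a-trimethyl-1,4,4a,5,6,7,8,8a-octahydronaphthalen-1-yl]-3-methylpentanoate (CNP0313905.1) | COC(=O)C[C@H](C)CC[C@@H]1C(CO)=CC[C@@H]2C(C)(C)[C@H](O)CC[C@@]12C | target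

Total step count: 16 steps.
Longest linear sequence: 16 steps (1 to 28).

Steps most likely to fail

Step 3 (key step). What may go wrong: the basic, very electron-rich diene may bind to or be degraded by the cationic chromium complex, and turnover at the trisubstituted dienophile may be so slow that the uncatalysed pathway, or addition across the formyl C=O, takes over. Enantiofacial control would then be lost. The fallback sets out from 4 and comes back at 7, and replaces the chiral catalyst by a stoichiometric chiral diene. (E)-4-Methoxybut-3-en-2-one is condensed with (2R,5R)-2,5-diphenylpyrrolidine to the vinylogous amide (E)-4-[(2R,5R)-2,5-diphenylpyrrolidin-1-yl]but-3-en-2-one F1. KN(SiMe3)2 and TBSCl in THF at −78 °C should convert it into the C2-symmetric diene (2R,5R)-1-[(1E)-3-(tert-butyldimethylsilyloxy)buta-1,3-dienyl]-2,5-diphenylpyrrolidine F2. Heating F2 with enal 4 in toluene is a thermal Diels–Alder reaction of a known class of chiral aminosiloxydienes that accepts α,β-disubstituted dienophiles, and should give the pyrrolidinyl cycloadduct F3, the phenyl groups of the auxiliary differentiating the diene faces. Dilute HCl in THF at 0 °C then removes the auxiliary and the silyl group and returns to 7. The auxiliary is drawn as (2R,5R); the antipode that gives the ring B configuration of 7 is the one used.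

Step 8. What may go wrong: the [3,3]-shift has to join a fully substituted ketene acetal carbon to C5 beside quaternary C10, so the rearrangement may stall. The ketene acetal is then lost by C-silylation or by hydrolysis back to the ester, or the allylic ester ionises and eliminates on heating. The fallback sets out from 12 and comes back at 19, and builds the quaternary carbon after the sigmatropic step instead of during it. Alcohol 12 is heated with N,N-dimethylacetamide dimethyl acetal in xylene at 140 °C. This Eschenmoser–Claisen rearrangement has the same suprafacial transfer from the C7 oxygen to C5 but uses an unsubstituted ketene N,O-acetal, and should give the N,N-dimethylacetamide-substituted cyclohexene F4. Two successive enolate methylations (LiN(iPr)2, MeI, THF, −78 °C, the second with DMPU) should lead through the monomethyl amide F5 to the α,α-dimethyl amide F6. Methyllithium in Et2O then adds once to the tertiary amide and releases methyl ketone 19 on aqueous work-up.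

Step 14. What may go wrong: the Lewis acid may also attack the cis-alkene (hydrochlorination or migration of the double bond) or promote enolisation and condensation at the ketone, or the ether may ionise incompletely at low temperature. The fallback sets out from 23 and comes back at 28, and cleaves the benzyl ether reductively before the ester is made. Li in liquid NH3/THF at −78 °C should cleave the benzyl ether of carboxylate 23 and reduce the C3 ketone to the more stable equatorial alcohol, leaving the isolated alkene and the carboxylate alone, to give the dihydroxy acid F7. Trimethylsilyldiazomethane gives the dihydroxy methyl ester F8. TEMPO/PhI(OAc)2 in CH2Cl2 oxidises only the primary C17 alcohol, and DBU moves the alkene into conjugation to give the 3-hydroxy enal F9. NaBH4/CeCl3·7H2O in MeOH then reduces the formyl group to give 28.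

Further compounds

F1 | step 3 | (E)-4-[(2R,5R)-2,5-diphenylpyrrolidin-1-yl]but-3-en-2-one | CC(=O)/C=C/N1[C@H](CC[C@@H]1c2ccccc2)c3ccccc3
F2 | step 3 | (2R,5R)-1-[(1E)-3-(tert-butyldimethylsilyloxy)buta-1,3-dienyl]-2,5-diphenylpyrrolidine | C=C(O[Si](C)(C)C(C)(C)C)/C=C/N1[C@H](CC[C@@H]1c2ccccc2)c3ccccc3
F3 | step 3 | cycloadduct of F2 and 4 (pyrrolidinyl analogue of 6) | CC(C)(C)[Si](C)(C)OCC[C@H](C)CC[C@@H]1CC(O[Si](C)(C)C(C)(C)C)=CC(N2[C@H](CC[C@@H]2c3ccccc3)c4ccccc4)[C@@]1(C)C=O
F4 | step 8 | N,N-dimethylacetamide with the ring B C5 substituent (C5–CH2CONMe2 on the C20 face, C6=C7) | CC(C)(C)[Si](C)(C)OCC[C@H](C)CC[C@@H]1[C@@H](COCc2ccccc2)C=C[C@H](CC(=O)N(C)C)[C@@]1(C)C3OCCO3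
F5 | step 8 | α-methyl amide from F4 (C4 epimers) | CC(C)(C)[Si](C)(C)OCC[C@H](C)CC[C@@H]1[C@@H](COCc2ccccc2)C=C[C@H](C(C)C(=O)N(C)C)[C@@]1(C)C3OCCO3
F6 | step 8 | α,α-dimethyl amide from F5 | CC(C)(C)[Si](C)(C)OCC[C@H](C)CC[C@@H]1[C@@H](COCc2ccccc2)C=C[C@H](C(C)(C)C(=O)N(C)C)[C@@]1(C)C3OCCO3
F7 | step 14 | 3,17-dihydroxy C15 acid (C6=C7, equatorial C3–OH) | OC(=O)C[C@H](C)CC[C@@H]1[C@@H](CO)C=C[C@@H]2C(C)(C)[C@H](O)CC[C@@]12C
F8 | step 14 | methyl ester of F7 | COC(=O)C[C@H](C)CC[C@@H]1[C@@H](CO)C=C[C@@H]2C(C)(C)[C@H](O)CC[C@@]12C
F9 | step 14 | 3-hydroxy conjugated enal (C7=C8–C17HO) | COC(=O)C[C@H](C)CC[C@@H]1C(C=O)=CC[C@@H]2C(C)(C)[C@H](O)CC[C@@]12C
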